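**Plan**

- Retrosynthesis: the tiglate and the acetate are removed, the side-chain carbinol goes back to an aryl methyl ketone (masked as a dioxolane) and the enal CHO to the methyl of an isopropenyl group. The C3 oxygen is then tied to the isopropenyl carbon as an oxetane, which is cut across C3–C2 and O–CMe2 to an aryl aldehyde with an ortho O–CH=CMe2 ether.
- Enabling feature: on the dihydrofuran ring the C3 oxygen and the carbon substituent on C2 sit on the same face in a 1,3 relationship (O–C3–C2–C). They can therefore be two corners of an oxetane fused to the C2–C3 bond, whose eliminative opening returns the C3 hydroxyl and the exocyclic methylene.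
- Forward: the benzene ring is purchased, and ether, ketal, benzylic alcohol, enol ether and aldehyde are set up in five steps. One photochemical step then closes the dihydrofuran ring and the oxetane together. The oxetane is opened, and acetate, ketone, carbinol, tiglate and enal follow.
- Stereochemistry: the cis C2/C3 relationship comes from the four/five ring fusion, and the absolute (2S,3S) sense from lipase kinetic resolution of the racemic cis alcohol. The side-chain (R) centre is set afterwards by transfer hydrogenation with the (R,R) ruthenium catalyst, and the (E)-tiglate comes from the acyl chloride.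

Key step: step 6

Remark: the photoadduct and the alcohol from its opening are racemates, written with the SMILES of the enantiomer that is carried on; all starting materials are taken as purchased.

**Route**

Step 1
Reactants: 1 methyl 5-acetyl-2-hydroxybenzoate; 2 3-chloro-2-methylprop-1-ene
Product: 3 methyl 5-acetyl-2-[(2-methylprop-2-en-1-yl)oxy]benzoate
Conditions: K2CO3, NaI (cat.), DMF, 60 °C
Reagents that add atoms: 3-chloro-2-methylprop-1-ene (2), C=C(C)CCl
Why: Williamson ether synthesis; the acidic phenoxide displaces chloride from the allylic chloride with iodide as nucleophilic catalyst, and ketone and ester are inert.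

Step 2
Reactants: 3 methyl 5-acetyl-2-[(2-methylprop-2-en-1-yl)oxy]benzoate; 4 1,2-bis(trimethylsilyloxy)ethane
Product: 5 methyl 5-(2-methyl-1,3-dioxolan-2-yl)-2-[(2-methylprop-2-en-1-yl)oxy]benzoate
Conditions: TMSOCH2CH2OTMS (1.5 equiv), TMSOTf (5 mol%), CH2Cl2, −78 → −20 °C; pyridine quench
Reagents that add atoms: 1,2-bis(trimethylsilyloxy)ethane (4), C[Si](C)(C)OCCO[Si](C)(C)C
Why: Noyori ketalisation of the ketone to the 1,3-dioxolane at low temperature, which spares the methallyl ether and the ester and removes the second carbonyl chromophore and the hydride-sensitive ketone before steps 3 and 6.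

Step 3
Reactants: 5 methyl 5-(2-methyl-1,3-dioxolan-2-yl)-2-[(2-methylprop-2-en-1-yl)oxy]benzoate
Product: 7 {5-(2-methyl-1,3-dioxolan-2-yl)-2-[(2-methylprop-2-en-1-yl)oxy]phenyl}methanol, via methallyloxy aldehyde 6 (not isolated)
Conditions: LiAlH4, THF, 0 °C
Reagents that add atoms: none
Why: Hydride reduction of the ester through aldehyde 6 to the benzylic alcohol; the dioxolane, the aryl allyl ether and the alkene are inert to LiAlH4 at this temperature.

Step 4
Reactants: 7 {5-(2-methyl-1,3-dioxolan-2-yl)-2-[(2-methylprop-2-en-1-yl)oxy]phenyl}methanol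
Product: 8 {5-(2-methyl-1,3-dioxolan-2-yl)-2-[(2-methylprop-1-en-1-yl)oxy]phenyl}methanol
Conditions: KOtBu (3 equiv), DMSO, 25–50 °C, argon
Reagents that add atoms: none
Why: Base-mediated prototropic isomerisation of the 2-methylallyl ether to the 2-methylprop-1-enyl ether through the oxygen-substituted allyl anion, driven by conjugation with oxygen; the product has no E/Z geometry, the ketal is base-stable, and excess base is used because the free alcohol takes up one equivalent.

Step 5
Reactants: 8 {5-(2-methyl-1,3-dioxolan-2-yl)-2-[(2-methylprop-1-en-1-yl)oxy]phenyl}methanol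
Product: 9 5-(2-methyl-1,3-dioxolan-2-yl)-2-[(2-methylprop-1-en-1-yl)oxy]benzaldehyde
Conditions: MnO2, CH2Cl2, rt
Reagents that add atoms: none
Why: MnO2 oxidation selective for benzylic alcohols; it is neutral, so the acid-labile enol ether and ketal survive, and it stops at the aldehyde.

Step 6
Reactants: 9 5-(2-methyl-1,3-dioxolan-2-yl)-2-[(2-methylprop-1-en-1-yl)oxy]benzaldehyde
Product: 10 rac-(2aR,7bS)-2,2-dimethyl-6-(2-methyl-1,3-dioxolan-2-yl)-2a,7b-dihydro-2H-oxeto[3,2-b][1]benzofuran (cis-fused, racemic)
Conditions: hν (λ ≈ 350 nm, Pyrex), degassed benzene (0.01 M), 20 °C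
Reagents that add atoms: none
Why: Proposed new method: the n,π* excited aryl aldehyde (reacting from its triplet) should add through its electrophilic oxygen to the electron-rich distal carbon (CMe2) of the tethered enol ether, giving a 1,4-biradical (benzylic at the former carbonyl carbon, α-aryloxy at the O-bound carbon) that closes after spin inversion; the closest known reaction type is the intermolecular Paternò–Büchi reaction of aromatic aldehydes with cyclic enol ethers such as 2,3-dihydrofuran, which gives 2,6-dioxabicyclo[3.2.0]heptanes with this orientation, together with intramolecular [2+2] photocycloadditions of partners joined by three atoms that obey the rule of five. The dihydrofuran ring (C7b, C7a, C3a, O3, C2a) closes through the new C7b–C2a bond in the 5-exo-trig sense with respect to the enol ether double bond, and the oxetane (O1, C2, C2a, C7b) is completed by the O1–C2 bond and shares that C–C bond. The two new stereocentres C7b and C2a (later C3 and C2) are fixed relative to each other by the ring fusion, since a four-membered ring can only be cis-fused to a five-membered one; the substrate is achiral and no chiral influence is present, so the cis adduct forms as a racemate. The step needs the fused and not the bridged adduct, which the three-atom tether (C7a, C3a, O3) and the polarity of the enol ether secure, and it needs cycloaddition to win over hydrogen abstraction, which is helped because the O-bound carbon is vinylic and no sp3 C–H lies δ to the carbonyl. Enol ether geometry plays no part because the distal carbon carries two methyl groups, the dioxolane has no chromophore at the irradiation wavelength, and the product no longer absorbs there.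

Step 7
Reactants: 10 rac-(2aR,7bS)-2,2-dimethyl-6-(2-methyl-1,3-dioxolan-2-yl)-2a,7b-dihydro-2H-oxeto[3,2-b][1]benzofuran
Product: 11 rac-(2S,3S)-5-(2-methyl-1,3-dioxolan-2-yl)-2-(prop-1-en-2-yl)-2,3-dihydro-1-benzofuran-3-ol (cis, racemic)
Conditions: Et2Al(TMP) (4 equiv; from Et2AlCl + LiTMP, LiTMP from TMPH + n-BuLi), toluene, 0 °C → rt
Reagents that add atoms: none
Why: Proposed new method: aluminium should bind the oxetane oxygen while the hindered amide nitrogen removes a methyl hydrogen syn to the O–CMe2 bond through a six-membered cyclic transition state (Al, O, C, C, H, N), cleaving the bond to the tertiary carbon and leaving the C3–O bond and both stereocentres untouched; the closest known reactions are the aluminium amide isomerisation of epoxides to allylic alcohols and the superbase isomerisation of oxetanes to homoallylic alcohols, and loss of the C2 hydrogen together with the C3 oxygen (towards a benzofuran) is disfavoured because that hydrogen is anti to the oxygen in the cis-fused bicycle and cannot enter the cyclic pathway.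

Step 8
Reactants: 11 rac-(2S,3S)-5-(2-methyl-1,3-dioxolan-2-yl)-2-(prop-1-en-2-yl)-2,3-dihydro-1-benzofuran-3-ol; 12 vinyl acetate
Product: 13 (2S,3S)-5-(2-methyl-1,3-dioxolan-2-yl)-2-(prop-1-en-2-yl)-2,3-dihydro-1-benzofuran-3-yl acetate
Conditions: Burkholderia cepacia lipase (immobilised), vinyl acetate (3 equiv), MTBE, 35 °C, stopped near half conversion; chromatography removes the unreacted (2R,3R) enantiomer of 11
Reagents that add atoms: vinyl acetate (12), C=COC(C)=O
Why: Lipase-catalysed kinetic resolution by irreversible transesterification; by the empirical size rule for secondary alcohols (fused aryl carbon as the large group, C2 as the medium one) the (3S) carbinol has the spatial arrangement of the fast-reacting (R)-indan-1-ol, so the (2S,3S) enantiomer should be acetylated at oxygen with both centres untouched, and at most half of the racemate is carried on.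

Step 9
Reactants: 13 (2S,3S)-5-(2-methyl-1,3-dioxolan-2-yl)-2-(prop-1-en-2-yl)-2,3-dihydro-1-benzofuran-3-yl acetate
Product: 14 (2S,3S)-5-acetyl-2-(prop-1-en-2-yl)-2,3-dihydro-1-benzofuran-3-yl acetate
Conditions: PPTS (0.2 equiv), acetone/H2O (9:1), rt
Reagents that add atoms: water, O
Why: Acid-catalysed ketal hydrolysis; the ring oxygen para to the ketal carbon stabilises the intermediate oxocarbenium ion, so the dioxolane should fall under acid mild enough to leave the secondary acetate, the isopropenyl group and both ring stereocentres intact.

Step 10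
Reactants: 14 (2S,3S)-5-acetyl-2-(prop-1-en-2-yl)-2,3-dihydro-1-benzofuran-3-yl acetate
Product: 15 (2S,3S)-5-[(1R)-1-hydroxyethyl]-2-(prop-1-en-2-yl)-2,3-dihydro-1-benzofuran-3-yl acetate
Conditions: RuCl(p-cymene)[(R,R)-TsDPEN] (1 mol%), HCO2H/Et3N (5:2), 30 °C
Reagents that add atoms: none
Why: Noyori-type asymmetric transfer hydrogenation of an aryl methyl ketone; the (R,R) catalyst should deliver hydride to the Si face and set the (R) carbinol under catalyst control (the ring stereocentres are too remote to interfere), while the acetate and the isolated alkene are not reduced.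

Step 11
Reactants: 15 (2S,3S)-5-[(1R)-1-hydroxyethyl]-2-(prop-1-en-2-yl)-2,3-dihydro-1-benzofuran-3-yl acetate; 16 (2E)-2-methylbut-2-enoyl chloride
Product: 17 (1R)-1-[(2S,3S)-3-(acetyloxy)-2-(prop-1-en-2-yl)-2,3-dihydro-1-benzofuran-5-yl]ethyl (2E)-2-methylbut-2-enoate
Conditions: tigloyl chloride, pyridine, DMAP (cat.), CH2Cl2, 0 °C → rt
Reagents that add atoms: (2E)-2-methylbut-2-enoyl chloride (16), C/C=C(\C)C(Cl)=O
Why: DMAP-catalysed O-acylation of the secondary benzylic alcohol; the carbinol C–O bond is not broken, so the (R) centre is retained, and the (E) acyl group is the stable geometry.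

Step 12
Reactants: 17 (1R)-1-[(2S,3S)-3-(acetyloxy)-2-(prop-1-en-2-yl)-2,3-dihydro-1-benzofuran-5-yl]ethyl (2E)-2-methylbut-2-enoate
Product: 19 (1R)-1-[(2S,3S)-3-(acetyloxy)-2-(3-oxoprop-1-en-2-yl)-2,3-dihydro-1-benzofuran-5-yl]ethyl (2E)-2-methylbut-2-enoate (target), via allylic alcohol 18 (not isolated)
Conditions: SeO2 (2 equiv), 1,4-dioxane, 70 °C
Reagents that add atoms: selenium dioxide, O=[Se]=O
Why: Riley allylic oxidation: ene reaction of SeO2 at the terminal CH2 of the isolated 1,1-disubstituted alkene with hydrogen taken from the methyl group, [2,3]-shift to allylic alcohol 18 and further oxidation to the enal; the electron-poor tiglate alkene is a much weaker ene partner, abstraction of the C2 methine would need a strained exocyclic enol ether, and no stereocentre is touched.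

**Compound list**

1 | methyl 5-acetyl-2-hydroxybenzoate | COC(=O)c1cc(C(C)=O)ccc1O | starting material
2 | 3-chloro-2-methylprop-1-ene | C=C(C)CCl | starting material
3 | methyl 5-acetyl-2-[(2-methylprop-2-en-1-yl)oxy]benzoate | COC(=O)c1cc(C(C)=O)ccc1OCC(C)=C | intermediate
4 | 1,2-bis(trimethylsilyloxy)ethane | C[Si](C)(C)OCCO[Si](C)(C)C | starting material
5 | methyl 5-(2-methyl-1,3-dioxolan-2-yl)-2-[(2-methylprop-2-en-1-yl)oxy]benzoate | COC(=O)c1cc(C2(C)OCCO2)ccc1OCC(C)=C | intermediate
6 | 5-(2-methyl-1,3-dioxolan-2-yl)-2-[(2-methylprop-2-en-1-yl)oxy]benzaldehyde | O=Cc1cc(C2(C)OCCO2)ccc1OCC(C)=C | intermediate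
7 | {5-(2-methyl-1,3-dioxolan-2-yl)-2-[(2-methylprop-2-en-1-yl)oxy]phenyl}methanol | OCc1cc(C2(C)OCCO2)ccc1OCC(C)=C | intermediate
8 | {5-(2-methyl-1,3-dioxolan-2-yl)-2-[(2-methylprop-1-en-1-yl)oxy]phenyl}methanol | OCc1cc(C2(C)OCCO2)ccc1OC=C(C)C | intermediate
9 | 5-(2-methyl-1,3-dioxolan-2-yl)-2-[(2-methylprop-1-en-1-yl)oxy]benzaldehyde | O=Cc1cc(C2(C)OCCO2)ccc1OC=C(C)C | intermediate
10 | rac-(2aR,7bS)-2,2-dimethyl-6-(2-methyl-1,3-dioxolan-2-yl)-2a,7b-dihydro-2H-oxeto[3,2-b][1]benzofuran (cis-fused racemate) | CC1(C)O[C@H]2c3cc(C4(C)OCCO4)ccc3O[C@@H]12 | intermediate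
11 | rac-(2S,3S)-5-(2-methyl-1,3-dioxolan-2-yl)-2-(prop-1-en-2-yl)-2,3-dihydro-1-benzofuran-3-ol (cis racemate) | C=C(C)[C@@H]1Oc2ccc(C3(C)OCCO3)cc2[C@@H]1O | intermediate
12 | vinyl acetate | C=COC(C)=O | starting material
13 | (2S,3S)-5-(2-methyl-1,3-dioxolan-2-yl)-2-(prop-1-en-2-yl)-2,3-dihydro-1-benzofuran-3-yl acetate | C=C(C)[C@@H]1Oc2ccc(C3(C)OCCO3)cc2[C@@H]1OC(C)=O | intermediate
14 | (2S,3S)-5-acetyl-2-(prop-1-en-2-yl)-2,3-dihydro-1-benzofuran-3-yl acetate | C=C(C)[C@@H]1Oc2ccc(C(C)=O)cc2[C@@H]1OC(C)=O | intermediate
15 | (2S,3S)-5-[(1R)-1-hydroxyethyl]-2-(prop-1-en-2-yl)-2,3-dihydro-1-benzofuran-3-yl acetate | C=C(C)[C@@H]1Oc2ccc([C@@H](C)O)cc2[C@@H]1OC(C)=O | intermediate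
16 | (2E)-2-methylbut-2-enoyl chloride (tigloyl chloride) | C/C=C(\C)C(Cl)=O | starting material
17 | (1R)-1-[(2S,3S)-3-(acetyloxy)-2-(prop-1-en-2-yl)-2,3-dihydro-1-benzofuran-5-yl]ethyl (2E)-2-methylbut-2-enoate | C=C(C)[C@@H]1Oc2ccc([C@@H](C)OC(=O)/C(C)=C/C)cc2[C@@H]1OC(C)=O | intermediate
18 | (1R)-1-[(2S,3S)-3-(acetyloxy)-2-(3-hydroxyprop-1-en-2-yl)-2,3-dihydro-1-benzofuran-5-yl]ethyl (2E)-2-methylbut-2-enoate | C=C(CO)[C@@H]1Oc2ccc([C@@H](C)OC(=O)/C(C)=C/C)cc2[C@@H]1OC(C)=O | intermediate
19 | (1R)-1-[(2S,3S)-3-(acetyloxy)-2-(3-oxoprop-1-en-2-yl)-2,3-dihydro-1-benzofuran-5-yl]ethyl (2E)-2-methylbut-2-enoate | C=C(C=O)[C@@H]1Oc2ccc([C@@H](C)OC(=O)/C(C)=C/C)cc2[C@@H]1OC(C)=O | target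

**Summary and risks**

Total step count: 12. Longest linear sequence: 12 steps (from 1).

Steps most likely to fail:

1. Step 6 (photocycloaddition). The excited aldehyde may decay without forming the oxetane, through charge-transfer quenching by the enol ether, arene–alkene cycloaddition from a π,π* triplet, or intermolecular coupling. Fallback with known chemistry, leaving the oxetane aside: starting from alcohol 7, MnO2 oxidation (CH2Cl2, rt) gives the 2-methylallyl ether aldehyde 6, now isolated. Irradiation of 6 (≈ 350 nm, benzene) should trigger abstraction of an allylic O–CH2 hydrogen by the excited carbonyl and Norrish–Yang cyclisation of the resulting 1,5-biradical. This is the δ-hydrogen abstraction–cyclisation known for ortho-alkoxy and ortho-benzyloxy aryl aldehydes and ketones, which leads to 2,3-dihydrobenzofuran-3-ols. It should give the 2-isopropenyl-3-ols directly, as the cis racemate 11 and the trans racemate rac-(2R,3S)-5-(2-methyl-1,3-dioxolan-2-yl)-2-(prop-1-en-2-yl)-2,3-dihydro-1-benzofuran-3-ol F1. The cis isomer is separated by chromatography on silica and re-enters the route at 11 before step 8, so steps 4 to 7 are bypassed.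

2. Step 7 (oxetane opening). The oxetane may be too unreactive towards the aluminium amide, the ketal may tie up the Lewis acid, or ionisation at the benzylic C3–O bond may lead towards a benzofuran. Fallback with known chemistry, giving up Lewis-acid assistance for a purely base-driven β-elimination: racemic 10 is treated with the mixed lithium–potassium amide base LDA/KOtBu (THF, −50 °C → 0 °C), the superbase isomerisation described for oxetanes to homoallylic alcohols. The methyl hydrogens are again the only ones that can reach a syn arrangement with the breaking O–CMe2 bond. The fallback sets out from 10, returns at 11 and makes no new compound (F0).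

3. Step 8 (lipase resolution). Acylation of the hindered cis alcohol may be slow, or the enzyme may discriminate poorly or in the opposite sense between the two enantiomers. Fallback, replacing enzymatic selection by physical separation of enantiomers: racemic 11 is acetylated without selection (Ac2O, pyridine, DMAP, CH2Cl2, 0 °C). This should give 13 together with its enantiomer (2R,3R)-5-(2-methyl-1,3-dioxolan-2-yl)-2-(prop-1-en-2-yl)-2,3-dihydro-1-benzofuran-3-yl acetate F2. The two are separated by preparative chromatography on a chiral stationary phase (amylose tris(3,5-dimethylphenylcarbamate), hexane/2-propanol), and the configuration of the collected fraction is assigned by circular dichroism compared with calculation. The route is rejoined at 13.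

Further compounds
F1 | step 6 | rac-(2R,3S)-5-(2-methyl-1,3-dioxolan-2-yl)-2-(prop-1-en-2-yl)-2,3-dihydro-1-benzofuran-3-ol (trans racemate) | C=C(C)[C@H]1Oc2ccc(C3(C)OCCO3)cc2[C@@H]1O
F0 | step 7 | none | none
F2 | step 8 | (2R,3R)-5-(2-methyl-1,3-dioxolan-2-yl)-2-(prop-1-en-2-yl)-2,3-dihydro-1-benzofuran-3-yl acetate | C=C(C)[C@H]1Oc2ccc(C3(C)OCCO3)cc2[C@H]1OC(C)=O
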